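The ten-membered ring is opened at C5–C6, the bond joining the free carbinol to the lactone carbinol; with the C8 oxygen and the C3=C4 double bond this is an oxy-Cope retron. The precursor is a 7-oxanorbornenol that carries, cis on its exo face, an (E)-silyl enol ether at C3 and a 2-silyloxyfuran at the carbinol carbon C8. Its anionic oxy-Cope rearrangement, held in a boat by the bicycle, forms C5–C6, expands the six-membered carbocycle to the ten-membered one with C3=C4 cis, sets C5 and C6, and delivers the lactone ring as its silyl ketene acetal. The oxygen bridge ends as the C2 ketone oxygen.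

Key step: step 11

Remark on locants: C2 is the ketone carbon, C1=C10 and C3=C4 the ring double bonds (C14 and C15 their methyl groups), C5 the free carbinol, C6 the lactone carbinol, C7 the ring-fusion carbon, C8 the tiglate carbinol, C9 the CH2, and C11/C12/C13 the lactone α-carbon, carbonyl carbon and exocyclic methylene. The same locants are used for every intermediate; in the 7-oxanorbornenes C2 and C9 are the bridgeheads.
Assumption: 4-bromofuran-2(5H)-one is taken as a catalogue compound.

Step 1
Reactants: 1 3-methylfuran; 2 methyl propiolate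
Product: 3 rac-methyl 5-methyl-7-oxabicyclo[2.2.1]hepta-2,5-diene-2-carboxylate
Conditions: AlCl3 (0.2 equiv), CH2Cl2, −30 °C, short contact, then Et3N
Reagents that add atoms: none
Why: Lewis-acid-promoted Diels–Alder reaction of a furan with an alkynoate, in which the more nucleophilic furan carbon next to the methyl group bonds to the β-carbon of the ynoate, so that the methyl group ends on C10 beside the bridgehead C9 and the ester on C3.

Step 2
Reactants: 3 rac-methyl 5-methyl-7-oxabicyclo[2.2.1]hepta-2,5-diene-2-carboxylate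
Product: 5 rac-methyl 3-exo-hydroxy-5-methyl-7-oxabicyclo[2.2.1]hept-5-ene-2-endo-carboxylate, via exo-boronate 4 (not isolated)
Conditions: B2pin2, CuCl (5 mol%), Xantphos (5 mol%), NaOt-Bu (10 mol%), MeOH, THF, 25 °C; then 30% H2O2, pH 7 phosphate buffer, 0 °C
Reagents that add atoms: bis(pinacolato)diboron, CC1(C)OB(OC1(C)C)B1OC(C)(C)C(C)(C)O1 (boron kept in 4 only); hydrogen peroxide, OO
Why: Copper-catalysed conjugate borylation of the strained enoate from the open exo face (then protonation of the copper enolate), followed by oxidation of the C–B bond with retention, places the C8 oxygen exo and trans to the ester.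

Step 3
Reactants: 5 rac-methyl 3-exo-hydroxy-5-methyl-7-oxabicyclo[2.2.1]hept-5-ene-2-endo-carboxylate
Product: 6 methyl (1R,2R,3R,4S)-3-hydroxy-5-methyl-7-oxabicyclo[2.2.1]hept-5-ene-2-carboxylate
Conditions: Candida antarctica lipase B (immobilised), vinyl acetate, t-BuOMe, 30 °C, to half conversion; chromatography
Reagents that add atoms: none
Why: Lipase-catalysed kinetic resolution by enantioselective acetylation, in which the empirical size rule for secondary alcohols (ester-bearing C3 as the large group) predicts that the (3S)-carbinol is acetylated and the needed (3R)-alcohol stays behind; this fixes the absolute sense of both bridgeheads.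

Step 4
Reactants: 6 methyl (1R,2R,3R,4S)-3-hydroxy-5-methyl-7-oxabicyclo[2.2.1]hept-5-ene-2-carboxylate
Product: 7 methyl (1R,4S)-5-methyl-3-oxo-7-oxabicyclo[2.2.1]hept-5-ene-2-carboxylate
Conditions: DMP (triacetoxy benziodoxolone periodinane), NaHCO3, CH2Cl2, 0 → 25 °C
Reagents that add atoms: none
Why: Periodinane oxidation of the secondary alcohol gives the β-keto ester under buffered conditions that spare the strained alkene.

Step 5
Reactants: 7 methyl (1R,4S)-5-methyl-3-oxo-7-oxabicyclo[2.2.1]hept-5-ene-2-carboxylate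
Product: 8 (1S,4S)-6-methyl-7-oxabicyclo[2.2.1]hept-5-en-2-one
Conditions: LiCl, H2O, DMSO, 120 °C
Reagents that add atoms: none
Why: Krapcho dealkoxycarbonylation (chloride attack on the methyl group, loss of CO2) removes the ester that steered the cycloaddition and leaves C3 as the only enolisable position, C9 being a bridgehead.

Step 6
Reactants: 9 ethyl acetate
Product: 11 triisopropyl(prop-1-yn-1-yloxy)silane, via lithium ynolate 10 (not isolated)
Conditions: CH2Br2, LiTMP, THF, −78 °C; n-BuLi, −78 → 0 °C; i-Pr3SiCl, −78 → 25 °C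
Reagents that add atoms: dibromomethane, BrCBr; chlorotriisopropylsilane, CC(C)[Si](Cl)(C(C)C)C(C)C
Why: Ester-to-ynolate homologation (addition of LiCHBr2, bromine–lithium exchange and 1,2-shift) and O-silylation with the bulky chlorosilane give the siloxyalkyne that holds C15, C4 and C5 with its oxygen.

Step 7
Reactants: 11 triisopropyl(prop-1-yn-1-yloxy)silane
Product: 13 (E)-[(2-bromoprop-1-en-1-yl)oxy]triisopropylsilane, via alkenylzirconocene chloride 12 (not isolated)
Conditions: Cp2Zr(H)Cl, CH2Cl2, 25 °C; then N-bromosuccinimide, 0 °C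
Reagents that add atoms: Cp2Zr(H)Cl, [H][Zr](Cl)(C1C=CC=C1)C1C=CC=C1 (zirconium kept in 12 only); N-bromosuccinimide, O=C1CCC(=O)N1Br
Why: Hydrozirconation adds H and Zr syn with zirconium on the carbon remote from oxygen, and bromodezirconation with retention gives the bromide with Br trans to the silyloxy group, the geometry needed for the (E)-enol ether.

Step 8
Reactants: 8 (1S,4S)-6-methyl-7-oxabicyclo[2.2.1]hept-5-en-2-one; 13 (E)-[(2-bromoprop-1-en-1-yl)oxy]triisopropylsilane
Product: 15 (1S,3R,4R)-6-methyl-3-exo-[(E)-1-(triisopropylsilyloxy)prop-1-en-2-yl]-7-oxabicyclo[2.2.1]hept-5-en-2-one, via chlorozinc enolate 14 (not isolated)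
Conditions: LiHMDS, THF, −78 °C; ZnCl2; Pd(dba)2 (5 mol%), P(t-Bu)3 (5 mol%), 25 °C
Reagents that add atoms: ZnCl2, Cl[Zn]Cl (zinc kept in 14 only)
Why: Palladium-catalysed α-alkenylation of a ketone enolate with retention of alkene geometry; reductive elimination from the exo-bound palladium enolate puts the alkenyl group exo, and the weakly basic zinc enolate should avoid epimerisation at C3.

Step 9
Reactants: 16 4-bromofuran-2(5H)-one
Product: 17 [(4-bromofuran-2-yl)oxy]triisopropylsilane
Conditions: i-Pr3SiOTf, Et3N, CH2Cl2, 0 °C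
Reagents that add atoms: triisopropylsilyl triflate, CC(C)[Si](OS(=O)(=O)C(F)(F)F)(C(C)C)C(C)C
Why: Soft enolisation and O-silylation of the butenolide give the aromatic 2-silyloxyfuran, the masked γ-lactone (O, C6, C7, C11, C12).

Step 10
Reactants: 15 (1S,3R,4R)-6-methyl-3-exo-[(E)-1-(triisopropylsilyloxy)prop-1-en-2-yl]-7-oxabicyclo[2.2.1]hept-5-en-2-one; 17 [(4-bromofuran-2-yl)oxy]triisopropylsilane
Product: 19 (1S,2R,3R,4R)-6-methyl-3-exo-[(E)-1-(triisopropylsilyloxy)prop-1-en-2-yl]-2-exo-[5-(triisopropylsilyloxy)furan-3-yl]-7-oxabicyclo[2.2.1]hept-5-en-2-ol, via furyllithium 18 (not isolated)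
Conditions: 17, n-BuLi, THF, −78 °C; CeCl3; then 15, −78 °C; aq. NH4Cl
Reagents that add atoms: n-butyllithium, [Li]CCCC (lithium kept in 18 only)
Why: Bromine–lithium exchange and transmetalation give a weakly basic furylcerium reagent that adds to the ketone (1,2-addition) from the exo face left open by the oxygen bridge, the endo face being screened by the C1=C10 bridge, so that the furyl group is exo and cis to the alkenyl group and the hydroxyl is endo.

Step 11
Reactants: 19 (1S,2R,3R,4R)-6-methyl-3-exo-[(E)-1-(triisopropylsilyloxy)prop-1-en-2-yl]-2-exo-[5-(triisopropylsilyloxy)furan-3-yl]-7-oxabicyclo[2.2.1]hept-5-en-2-ol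
Product: 22 bridged Mannich keto lactone (2R,5S,6R,7S,9S), via potassium enolate 20 (not isolated), via keto silyl ketene acetal 21 (not isolated)
Conditions: KH, 18-crown-6, THF, −40 → 0 °C; AcOH (1 equiv), −78 °C; CH2=NMe2+ I−, CH2Cl2, −78 → 0 °C; aq. NaHCO3
Reagents that add atoms: potassium hydride, [K+].[H-] (potassium kept in 20 only); dimethylmethyleneiminium iodide, C=[N+](C)C.[I-]
Why: KH/18-crown-6 gives the naked C8 alkoxide, whose C3–C8 σ-bond breaks as C5 of the enol ether bonds to C6 of the silyloxyfuran in a [3,3]-sigmatropic shift (anionic oxy-Cope), driven by formation of the C7=C8 enolate and release of the strained bicyclo[2.2.1] frame. The closest known reaction type is the anionic oxy-Cope ring expansion of cis-1,2-dialkenylcycloalkanols, including cases in which a furan double bond takes part. One ring is closed, the ten-membered carbocycle, by pericyclic ring expansion of the six-membered ring (giving an 11-oxabicyclo[6.2.1]undecadiene); the lactone ring is already present as the furan and leaves the step as a cyclic silyl ketene acetal. The eclipsed cis-exo,exo alkenyl groups allow only a boat transition state, in which the two oxygen-bearing termini, both trans to the breaking bond (E enol ether, furan oxygen), give the erythro C5/C6 pair, (5S,6R) from the (1S,2R,3R,4R) bicycle; C3=C4 comes out cis because the boat with the bridgehead C2 inside avoids the clash of the C4 methyl and the furan C11–H with the bridgeheads and avoids a trans double bond in the nine-membered oxacycle. C7 is set when AcOH protonates the enolate from its outer face, the inner face being covered by the transannular C3=C4 bond, which gives the cis ring fusion (7R in the target); the iminium salt then adds to the silyl ketene acetal (Mannich reaction) and stores the α-methylene group as its amine. The step needs the [3,3] shift to outrun alkoxide-accelerated retro-[4+2] cleavage to 3-methylfuran, which the pre-organised eclipsed termini and the low temperature should secure.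

Step 12
Reactants: 22 bridged Mannich keto lactone (2R,5S,6R,7S,9S)
Product: 24 hydroxy dienone (5S,6R,7R,8S), via hydroxy ketone 23 (not isolated)
Conditions: SmI2 (2.1 equiv), t-BuOH (1 equiv), THF, −78 °C; then 25 °C
Reagents that add atoms: none
Why: SmI2 cleaves the C9–O bond of the α-alkoxy ketone (reductive α-deoxygenation), and the resulting samarium C2 alkoxide then passes its carbinol hydrogen across the ring to C8 in a Meerwein–Ponndorf–Verley/Oppenauer 1,5-hydride shift, driven by formation of the cross-conjugated dienone and delivering hydride to the inner face of the C8 carbonyl (8S).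

Step 13
Reactants: 24 hydroxy dienone (5S,6R,7R,8S)
Product: 25 C8 tiglate (5S,6R,7R,8S)
Conditions: tigloyl chloride, Et3N, DMAP (cat.), CH2Cl2, 0 °C
Reagents that add atoms: tigloyl chloride, C/C=C(\C)C(Cl)=O
Why: DMAP-catalysed acylation of the only free hydroxyl installs the tiglate with retention at C8 and leaves the (E) geometry of the acyl group untouched.

Step 14
Reactants: 25 C8 tiglate (5S,6R,7R,8S)
Product: 27 O5-triisopropylsilyl ether of the target, via ammonium iodide 26 (not isolated)
Conditions: MeI, CH2Cl2–MeOH, 25 °C; then aq. NaHCO3, EtOAc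
Reagents that add atoms: iodomethane, CI (methyl kept in 26 only)
Why: Quaternisation of the Mannich base and mild base-induced β-elimination of trimethylamine (Hofmann-type elimination) unveil the α-methylene lactone late, after all reducing and nucleophilic steps.

Step 15
Reactants: 27 O5-triisopropylsilyl ether of the target
Product: 28 target germacranolide
Conditions: HF·pyridine, pyridine, THF, 0 → 25 °C
Reagents that add atoms: none
Why: Fluoride cleavage of the silyl ether under weakly acidic, buffered conditions frees the C5 hydroxyl without base-induced oxa-Michael addition to the methylene lactone or dehydration of the cis γ-hydroxy enone.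

Compound list
1 | 3-methylfuran | Cc1ccoc1 | starting material
2 | methyl propiolate | C#CC(=O)OC | starting material
3 | rac-methyl 5-methyl-7-oxabicyclo[2.2.1]hepta-2,5-diene-2-carboxylate | CC1=CC2OC1C=C2C(=O)OC | intermediate
4 | rac-methyl 3-exo-(4,4,5,5-tetramethyl-1,3,2-dioxaborolan-2-yl)-5-methyl-7-oxabicyclo[2.2.1]hept-5-ene-2-endo-carboxylate (racemate; one enantiomer drawn) | CC1=C[C@@H]2[C@H](C(=O)OC)[C@@H](B3OC(C)(C)C(C)(C)O3)[C@H]1O2 | intermediate
5 | rac-methyl 3-exo-hydroxy-5-methyl-7-oxabicyclo[2.2.1]hept-5-ene-2-endo-carboxylate (racemate; one enantiomer drawn) | CC1=C[C@@H]2[C@H](C(=O)OC)[C@@H](O)[C@H]1O2 | intermediate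
6 | methyl (1R,2R,3R,4S)-3-hydroxy-5-methyl-7-oxabicyclo[2.2.1]hept-5-ene-2-carboxylate | CC1=C[C@@H]2[C@H](C(=O)OC)[C@@H](O)[C@H]1O2 | intermediate
7 | methyl (1R,4S)-5-methyl-3-oxo-7-oxabicyclo[2.2.1]hept-5-ene-2-carboxylate (C2 epimers and enol) | CC1=C[C@@H]2C(C(=O)OC)C(=O)[C@H]1O2 | intermediate
8 | (1S,4S)-6-methyl-7-oxabicyclo[2.2.1]hept-5-en-2-one | CC1=C[C@@H]2CC(=O)[C@H]1O2 | intermediate
9 | ethyl acetate | CCOC(C)=O | starting material
10 | lithium prop-1-yn-1-olate | CC#C[O-].[Li+] | intermediate
11 | triisopropyl(prop-1-yn-1-yloxy)silane | CC#CO[Si](C(C)C)(C(C)C)C(C)C | intermediate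
12 | chlorobis(cyclopentadienyl)[(E)-1-(triisopropylsilyloxy)prop-1-en-2-yl]zirconium | C/C(=C\O[Si](C(C)C)(C(C)C)C(C)C)[Zr](Cl)(C1C=CC=C1)C1C=CC=C1 | intermediate
13 | (E)-[(2-bromoprop-1-en-1-yl)oxy]triisopropylsilane | C/C(Br)=C\O[Si](C(C)C)(C(C)C)C(C)C | intermediate
14 | chlorozinc enolate of 8 | CC1=C[C@@H]2C=C(O[Zn]Cl)[C@H]1O2 | intermediate
15 | (1S,3R,4R)-6-methyl-3-exo-[(E)-1-(triisopropylsilyloxy)prop-1-en-2-yl]-7-oxabicyclo[2.2.1]hept-5-en-2-one | CC1=C[C@@H]2[C@@H](/C(C)=C/O[Si](C(C)C)(C(C)C)C(C)C)C(=O)[C@H]1O2 | intermediate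
16 | 4-bromofuran-2(5H)-one | O=C1C=C(Br)CO1 | starting material
17 | [(4-bromofuran-2-yl)oxy]triisopropylsilane | Brc1coc(O[Si](C(C)C)(C(C)C)C(C)C)c1 | intermediate
18 | [5-(triisopropylsilyloxy)furan-3-yl]lithium | [Li]c1coc(O[Si](C(C)C)(C(C)C)C(C)C)c1 | intermediate
19 | (1S,2R,3R,4R)-6-methyl-3-exo-[(E)-1-(triisopropylsilyloxy)prop-1-en-2-yl]-2-exo-[5-(triisopropylsilyloxy)furan-3-yl]-7-oxabicyclo[2.2.1]hept-5-en-2-ol | CC1=C[C@@H]2[C@@H](/C(C)=C/O[Si](C(C)C)(C(C)C)C(C)C)[C@@](O)(c3coc(O[Si](C(C)C)(C(C)C)C(C)C)c3)[C@H]1O2 | intermediate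
20 | potassium C7=C8 enolate of the 2,9-epoxy-bridged ten-membered ring: (5S,6R), 3Z, 5-silyloxy, lactone ring as 2-silyloxy-dihydrofuran (C11=C12) | [K+].[O-]/C2=C1\C=C(O[Si](C(C)C)(C(C)C)C(C)C)O[C@H]1[C@@H](O[Si](C(C)C)(C(C)C)C(C)C)/C(C)=C\[C@H]3C=C(C)[C@@H]2O3 | intermediate
21 | (2R,5S,6R,7S,9S)-2,9-epoxy-8-oxo-5-(triisopropylsilyloxy)germacra-1(10),3Z-diene carrying the lactone as its triisopropylsilyl ketene acetal (O–C12(OSi)=C11) | O=C1[C@H]2O[C@H](C=C2C)/C=C(/C)[C@H](O[Si](C(C)C)(C(C)C)C(C)C)[C@@H]3OC(O[Si](C(C)C)(C(C)C)C(C)C)=C[C@H]13 | intermediate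
22 | (2R,5S,6R,7S,9S)-13-(dimethylamino)-2,9-epoxy-8-oxo-5-(triisopropylsilyloxy)germacra-1(10),3Z-dien-12,6-olide (C11 epimers) | CN(C)CC1C(=O)O[C@@H]2[C@H]1C(=O)[C@H]3O[C@H](C=C3C)/C=C(/C)[C@@H]2O[Si](C(C)C)(C(C)C)C(C)C | intermediate
23 | (2R,5S,6R,7S)-13-(dimethylamino)-2-hydroxy-8-oxo-5-(triisopropylsilyloxy)germacra-1(10)Z,3Z-dien-12,6-olide (C11 epimers) | CN(C)CC1C(=O)O[C@@H]2[C@H]1C(=O)C/C(C)=C\[C@@H](O)/C=C(/C)[C@@H]2O[Si](C(C)C)(C(C)C)C(C)C | intermediate
24 | (5S,6R,7R,8S)-13-(dimethylamino)-8-hydroxy-2-oxo-5-(triisopropylsilyloxy)germacra-1(10)Z,3Z-dien-12,6-olide (C11 epimers) | CN(C)CC1C(=O)O[C@@H]2[C@H]1[C@@H](O)C/C(C)=C\C(=O)/C=C(/C)[C@@H]2O[Si](C(C)C)(C(C)C)C(C)C | intermediate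
25 | (5S,6R,7R,8S)-13-(dimethylamino)-2-oxo-8-tigloyloxy-5-(triisopropylsilyloxy)germacra-1(10)Z,3Z-dien-12,6-olide (C11 epimers) | CN(C)CC1C(=O)O[C@@H]2[C@H]1[C@@H](OC(=O)/C(C)=C/C)C/C(C)=C\C(=O)/C=C(/C)[C@@H]2O[Si](C(C)C)(C(C)C)C(C)C | intermediate
26 | trimethylammonium iodide of 25 | C[N+](C)(C)CC1C(=O)O[C@@H]2[C@H]1[C@@H](OC(=O)/C(C)=C/C)C/C(C)=C\C(=O)/C=C(/C)[C@@H]2O[Si](C(C)C)(C(C)C)C(C)C.[I-] | intermediate
27 | (5S,6R,7R,8S)-2-oxo-8-tigloyloxy-5-(triisopropylsilyloxy)germacra-1(10)Z,3Z,11(13)-trien-12,6-olide | C=C1C(=O)O[C@@H]2[C@H]1[C@@H](OC(=O)/C(C)=C/C)C/C(C)=C\C(=O)/C=C(/C)[C@@H]2O[Si](C(C)C)(C(C)C)C(C)C | intermediate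
28 | (5S,6R,7R,8S)-5-hydroxy-2-oxo-8-tigloyloxygermacra-1(10)Z,3Z,11(13)-trien-12,6-olide | C=C1C(=O)O[C@@H]2[C@H]1[C@@H](OC(=O)/C(C)=C/C)C/C(C)=C\C(=O)/C=C(/C)[C@@H]2O | target

Total step count: 15. Longest linear sequence: 12 steps (steps 1–5, 8, 10–15).

Steps most likely to fail

First, step 11: the potassium alkoxide of 19 may fragment by alkoxide-accelerated retro-[4+2] cycloreversion (loss of 3-methylfuran), or react through the other boat and give the trans C3=C4 isomer, before or instead of the wanted [3,3] shift. The fallback removes the oxyanion and sets out from 19. O-Silylation of the tertiary hydroxyl (Me3SiCl, imidazole, DMF) should give the C8-O-trimethylsilyl ether F1. Neutral thermal silyloxy-Cope rearrangement of F1 (toluene, 100 °C, base-washed glass) should give the ring-expanded trimethylsilyl enol ether F2. MeLi (THF, −78 °C) frees the lithium enolate from F2, and AcOH protonates it from the outer face. The fallback comes back to the route at 21, which is treated with the iminium salt as in step 11.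

Second, step 12: the transannular hydride transfer may be slower than enolisation of the C8 ketone toward C7 with loss of the C6 carboxylate (β-elimination of the lactone), or the C2 alkoxide may rest as its hemiketal with C8. The fallback separates the two events and sets out from 22. SmI2/MeOH at −78 °C with a cold acidic quench gives 23, now isolated. External reduction of 23 (NaBH4, CeCl3·7H2O, MeOH, −78 °C), expected from the outer face of the carbonyl, should give the (8R)-diol F3. MnO2 (CH2Cl2) oxidises only the doubly allylic C2 carbinol of F3 and should give the (8R)-hydroxy dienone F4. Mitsunobu esterification of F4 with tiglic acid (PPh3, DIAD, THF) inverts C8, and the fallback comes back to the route at 25. Should the borohydride give the (8S) epimer instead, MnO2 leads straight to 24.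

Third, step 8: the alkenylpalladium intermediate may add across the strained C1=C10 double bond (Heck-type carbopalladation) instead of coupling with the enolate, and the product may epimerise at C3 through its own enolate. The fallback sets out from 8. Its zinc enolate is brominated on the exo face (LiHMDS, ZnCl2, then N-bromosuccinimide, −78 °C), which should give the exo-bromo ketone F5. Nickel-catalysed cross-coupling of F5 with the alkenylzirconocene chloride 12 (NiCl2·glyme, bis(oxazoline) ligand, DME, 10 °C) forms the C3–C4 bond through a C3 radical, which is captured on the exo face. The fallback comes back to the route at 15.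

Further compounds
F1 | step 11 | C8-O-trimethylsilyl ether of 19 | CC1=C[C@@H]2[C@@H](/C(C)=C/O[Si](C(C)C)(C(C)C)C(C)C)[C@@](O[Si](C)(C)C)(c3coc(O[Si](C(C)C)(C(C)C)C(C)C)c3)[C@H]1O2
F2 | step 11 | ring-expanded trimethylsilyl enol ether (C7=C8) of the 2,9-epoxy-bridged ketone | C[Si](C)(C)O/C2=C1\C=C(O[Si](C(C)C)(C(C)C)C(C)C)O[C@H]1[C@@H](O[Si](C(C)C)(C(C)C)C(C)C)/C(C)=C\[C@H]3C=C(C)[C@@H]2O3
F3 | step 12 | (8R)-diol: (2R,5S,6R,7R,8R)-13-(dimethylamino)-2,8-dihydroxy-5-(triisopropylsilyloxy)germacra-1(10)Z,3Z-dien-12,6-olide | CN(C)CC1C(=O)O[C@@H]2[C@H]1[C@H](O)C/C(C)=C\[C@@H](O)/C=C(/C)[C@@H]2O[Si](C(C)C)(C(C)C)C(C)C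
F4 | step 12 | (8R)-hydroxy dienone: (5S,6R,7R,8R)-13-(dimethylamino)-8-hydroxy-2-oxo-5-(triisopropylsilyloxy)germacra-1(10)Z,3Z-dien-12,6-olide | CN(C)CC1C(=O)O[C@@H]2[C@H]1[C@H](O)C/C(C)=C\C(=O)/C=C(/C)[C@@H]2O[Si](C(C)C)(C(C)C)C(C)C
F5 | step 8 | exo-bromo ketone: (1S,3R,4R)-3-exo-bromo-6-methyl-7-oxabicyclo[2.2.1]hept-5-en-2-one | CC1=C[C@@H]2[C@@H](Br)C(=O)[C@H]1O2
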